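The depside ester is disconnected at the O–C4 bond of ring B (the methyl benzoate ring) instead of at the acyl C–O bond. This uses two facts: C4 of ring B lies para to the C1 CO2Me group, and the ring A carbonyl carbon is walled in by the C2 oxygen substituent and the C6 methyl. The ring A carboxylate therefore serves as nucleophile and ring B, as a diaryliodonium salt with a 2,4,6-trimethoxyphenyl dummy, as electrophile. One heating step forms the aryl C–O bond and gives the tri-O-benzyl depside from the bis(benzyloxy) chloro acid and the 2-benzyloxy iodonium tosylate; BCl3 then frees the three phenols.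

Key step: step 9

Remark: ring A is the chlorinated acyl ring and ring B the methyl benzoate ring, each numbered as a benzoate (C1 bears the carbonyl carbon); the target has no stereocentre.

Step 1
Reactants: 1 methyl 2,4-dihydroxy-3,6-dimethylbenzoate
Product: 2 methyl 5-chloro-2,4-dihydroxy-3,6-dimethylbenzoate
Conditions: SO2Cl2 (1.05 equiv), CH2Cl2, 0 → 25 °C
Reagents that add atoms: sulfuryl chloride, O=S(=O)(Cl)Cl
Why: Electrophilic aromatic chlorination should occur at C5, the only unsubstituted ring carbon, which is activated ortho to the C4 hydroxyl and para to the C2 hydroxyl.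

Step 2
Reactants: 2 methyl 5-chloro-2,4-dihydroxy-3,6-dimethylbenzoate; 3 benzyl bromide
Product: 4 methyl 2,4-bis(benzyloxy)-5-chloro-3,6-dimethylbenzoate
Conditions: BnBr (2.4 equiv in all), K2CO3 (3 equiv), DMF, 60 °C
Reagents that add atoms: benzyl bromide (second equivalent of 3), BrCc1ccccc1
Why: Double Williamson etherification in warm DMF should alkylate both phenoxides on oxygen, each consuming one equivalent of benzyl bromide and including the chelated C2 hydroxyl, while the hindered methyl ester stays intact.

Step 3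
Reactants: 4 methyl 2,4-bis(benzyloxy)-5-chloro-3,6-dimethylbenzoate
Product: 5 2,4-bis(benzyloxy)-5-chloro-3,6-dimethylbenzoic acid
Conditions: n-PrSH, n-BuLi, THF–HMPA, 0 → 25 °C; then 1 M HCl
Reagents that add atoms: none
Why: Nucleophilic dealkylation of a hindered methyl ester (SN2 at the O-methyl carbon) should succeed because the soft thiolate attacks the open methyl group and not the shielded carbonyl, and at room temperature the benzyl ethers and the unactivated aryl chloride should be left alone.

Step 4
Reactants: 1 methyl 2,4-dihydroxy-3,6-dimethylbenzoate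
Product: 6 methyl 2-hydroxy-3,6-dimethyl-4-{[(trifluoromethyl)sulfonyl]oxy}benzoate
Conditions: Tf2O (1.05 equiv), pyridine, CH2Cl2, −20 → 0 °C
Reagents that add atoms: trifluoromethanesulfonic anhydride, O=S(=O)(OS(=O)(=O)C(F)(F)F)C(F)(F)F
Why: Selective O-sulfonylation should take the free C4 hydroxyl, because the C2 hydroxyl is hydrogen-bonded to the ester carbonyl and flanked by the ester and the C3 methyl.

Step 5
Reactants: 6 methyl 2-hydroxy-3,6-dimethyl-4-{[(trifluoromethyl)sulfonyl]oxy}benzoate; 3 benzyl bromide
Product: 7 methyl 2-(benzyloxy)-3,6-dimethyl-4-{[(trifluoromethyl)sulfonyl]oxy}benzoate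
Conditions: BnBr (1.2 equiv), K2CO3, DMF, 40 °C
Reagents that add atoms: none
Why: Williamson etherification of the remaining chelated phenol should proceed under mild carbonate conditions that an aryl triflate tolerates, the reactive benzyl bromide capturing the phenoxide before it can attack a sulfonyl group.

Step 6
Reactants: 7 methyl 2-(benzyloxy)-3,6-dimethyl-4-{[(trifluoromethyl)sulfonyl]oxy}benzoate
Product: 8 methyl 2-(benzyloxy)-3,6-dimethyl-4-(4,4,5,5-tetramethyl-1,3,2-dioxaborolan-2-yl)benzoate
Conditions: B2pin2, Pd(dppf)Cl2 (5 mol %), KOAc, 1,4-dioxane, 90 °C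
Reagents that add atoms: bis(pinacolato)diboron, CC1(C)OB(OC1(C)C)B1OC(C)(C)C(C)(C)O1
Why: Miyaura borylation should work because zerovalent palladium inserts into the aryl C–OTf bond, and acetate-assisted transmetalation with the diboron followed by reductive elimination gives the boronate without affecting ester or benzyl ether.

Step 7
Reactants: 8 methyl 2-(benzyloxy)-3,6-dimethyl-4-(4,4,5,5-tetramethyl-1,3,2-dioxaborolan-2-yl)benzoate
Product: 9 methyl 2-(benzyloxy)-4-iodo-3,6-dimethylbenzoate
Conditions: CuI (10 mol %), 1,10-phenanthroline (20 mol %), KI, MeOH–H2O, air, 80 °C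
Reagents that add atoms: potassium iodide, [K+].[I-]
Why: Copper-mediated iododeboronation (an oxidative halogenation related to Chan–Lam coupling) places iodine at C4 through boron-to-copper transmetalation, which avoids electrophilic iodination at the free C5 position para to the benzyloxy group.

Step 8
Reactants: 9 methyl 2-(benzyloxy)-4-iodo-3,6-dimethylbenzoate; 10 1,3,5-trimethoxybenzene
Product: 12 [3-(benzyloxy)-4-(methoxycarbonyl)-2,5-dimethylphenyl](2,4,6-trimethoxyphenyl)iodonium p-toluenesulfonate, via hydroxy(tosyloxy)iodane 11 (not isolated)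
Conditions: mCPBA (1.1 equiv), TsOH·H2O (1.0 equiv), MeCN, 77 °C; then 10, 77 °C; Et2O trituration
Reagents that add atoms: p-toluenesulfonic acid monohydrate, Cc1ccc(cc1)S(=O)(=O)O.O
Why: One-pot oxidation and arylation to a diaryliodonium salt should work because the peracid with TsOH oxidises the aryl iodide to the hydroxy(tosyloxy)-λ3-iodane, which the very nucleophilic trimethoxybenzene, added only after the peracid is consumed, attacks by electrophilic aromatic substitution with loss of water.

Step 9
Reactants: 5 2,4-bis(benzyloxy)-5-chloro-3,6-dimethylbenzoic acid; 12 [3-(benzyloxy)-4-(methoxycarbonyl)-2,5-dimethylphenyl](2,4,6-trimethoxyphenyl)iodonium p-toluenesulfonate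
Product: 15 methyl 2-(benzyloxy)-4-{[2,4-bis(benzyloxy)-5-chloro-3,6-dimethylbenzoyl]oxy}-3,6-dimethylbenzoate, via potassium carboxylate 13 (not isolated), via iodonium carboxylate 14 (not isolated)
Conditions: KOt-Bu (1.0 equiv), toluene, 25 °C; then 12 (1.1 equiv), 110 °C
Reagents that add atoms: none
Why: One equivalent of KOt-Bu converts acid 5 into potassium carboxylate 13, which displaces tosylate at trivalent iodine to give the T-shaped iodonium carboxylate 14, and ligand coupling at iodine then joins the carboxylate oxygen to the ipso carbon (C4) of ring B while 2-iodo-1,3,5-trimethoxybenzene departs. The closest known reaction type is the metal-free O-arylation of carboxylic acids with diaryliodonium salts that carry a trimethoxyphenyl auxiliary. No ring is closed and no stereocentre is created. The step needs chemoselective transfer of ring B instead of the auxiliary, which is secured because ring B is far less electron-rich (CO2Me para to iodine) and bears the C3 methyl ortho to iodine, whereas the tri-donor-substituted auxiliary stays bound to iodine. It also needs the carboxylate to be the only nucleophile, which the three benzyl ethers ensure, and since the new bond is made at oxygen the crowded acyl carbon of ring A (between C2–OBn and C6–Me) is never attacked. Exactly one equivalent of base leaves no free alkoxide that could deprotonate C5–H next to iodine and open aryne pathways.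

Step 10
Reactants: 15 methyl 2-(benzyloxy)-4-{[2,4-bis(benzyloxy)-5-chloro-3,6-dimethylbenzoyl]oxy}-3,6-dimethylbenzoate
Product: 16 methyl 4-[(5-chloro-2,4-dihydroxy-3,6-dimethylbenzoyl)oxy]-2-hydroxy-3,6-dimethylbenzoate
Conditions: BCl3 (1 M in CH2Cl2, 6 equiv), pentamethylbenzene (9 equiv), CH2Cl2, −78 °C; then MeOH–H2O
Reagents that add atoms: none
Why: Lewis acid debenzylation with a cation scavenger should free all three phenols at low temperature, since BCl3 activates each ether oxygen and pentamethylbenzene traps the benzyl cation by Friedel–Crafts alkylation, leaving the aryl chloride, the methyl ester and the depside ester untouched.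

Compound list
1 | methyl 2,4-dihydroxy-3,6-dimethylbenzoate | COC(=O)c1c(C)cc(O)c(C)c1O | starting material
2 | methyl 5-chloro-2,4-dihydroxy-3,6-dimethylbenzoate | COC(=O)c1c(C)c(Cl)c(O)c(C)c1O | intermediate
3 | benzyl bromide | BrCc1ccccc1 | starting material
4 | methyl 2,4-bis(benzyloxy)-5-chloro-3,6-dimethylbenzoate | COC(=O)c1c(C)c(Cl)c(OCc2ccccc2)c(C)c1OCc1ccccc1 | intermediate
5 | 2,4-bis(benzyloxy)-5-chloro-3,6-dimethylbenzoic acid | OC(=O)c1c(C)c(Cl)c(OCc2ccccc2)c(C)c1OCc1ccccc1 | intermediate
6 | methyl 2-hydroxy-3,6-dimethyl-4-{[(trifluoromethyl)sulfonyl]oxy}benzoate | COC(=O)c1c(C)cc(OS(=O)(=O)C(F)(F)F)c(C)c1O | intermediate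
7 | methyl 2-(benzyloxy)-3,6-dimethyl-4-{[(trifluoromethyl)sulfonyl]oxy}benzoate | COC(=O)c1c(C)cc(OS(=O)(=O)C(F)(F)F)c(C)c1OCc1ccccc1 | intermediate
8 | methyl 2-(benzyloxy)-3,6-dimethyl-4-(4,4,5,5-tetramethyl-1,3,2-dioxaborolan-2-yl)benzoate | COC(=O)c1c(C)cc(B2OC(C)(C)C(C)(C)O2)c(C)c1OCc1ccccc1 | intermediate
9 | methyl 2-(benzyloxy)-4-iodo-3,6-dimethylbenzoate | COC(=O)c1c(C)cc(I)c(C)c1OCc1ccccc1 | intermediate
10 | 1,3,5-trimethoxybenzene | COc1cc(OC)cc(OC)c1 | starting material
11 | methyl 2-(benzyloxy)-4-[hydroxy(tosyloxy)-λ3-iodanyl]-3,6-dimethylbenzoate (formed in the flask) | COC(=O)c1c(C)cc(I(O)OS(=O)(=O)c2ccc(C)cc2)c(C)c1OCc1ccccc1 | intermediate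
12 | [3-(benzyloxy)-4-(methoxycarbonyl)-2,5-dimethylphenyl](2,4,6-trimethoxyphenyl)iodonium p-toluenesulfonate | COC(=O)c1c(C)cc([I+]c2c(OC)cc(OC)cc2OC)c(C)c1OCc1ccccc1.Cc1ccc(S(=O)(=O)[O-])cc1 | intermediate
13 | potassium 2,4-bis(benzyloxy)-5-chloro-3,6-dimethylbenzoate (formed in the flask) | [K+].[O-]C(=O)c1c(C)c(Cl)c(OCc2ccccc2)c(C)c1OCc1ccccc1 | intermediate
14 | [3-(benzyloxy)-4-(methoxycarbonyl)-2,5-dimethylphenyl](2,4,6-trimethoxyphenyl)iodonium 2,4-bis(benzyloxy)-5-chloro-3,6-dimethylbenzoate (formed in the flask) | COC(=O)c1c(C)cc([I+]c2c(OC)cc(OC)cc2OC)c(C)c1OCc1ccccc1.[O-]C(=O)c1c(C)c(Cl)c(OCc2ccccc2)c(C)c1OCc1ccccc1 | intermediate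
15 | methyl 2-(benzyloxy)-4-{[2,4-bis(benzyloxy)-5-chloro-3,6-dimethylbenzoyl]oxy}-3,6-dimethylbenzoate | COC(=O)c1c(C)cc(OC(=O)c2c(C)c(Cl)c(OCc3ccccc3)c(C)c2OCc2ccccc2)c(C)c1OCc1ccccc1 | intermediate
16 | methyl 4-[(5-chloro-2,4-dihydroxy-3,6-dimethylbenzoyl)oxy]-2-hydroxy-3,6-dimethylbenzoate | COC(=O)c1c(C)cc(OC(=O)c2c(C)c(Cl)c(O)c(C)c2O)c(C)c1O | target

Total step count: 10
Longest linear sequence: 7 steps (1 → 6 → 7 → 8 → 9 → 12 → 15 → 16; the ring A branch 1 → 2 → 4 → 5 joins at step 9)

Steps most likely to fail

1. Step 9. Ligand coupling may deliver the trimethoxyphenyl group to oxygen instead of ring B, or ion exchange may stall because the potassium salt dissolves poorly in toluene, so that the iodonium salt decomposes on heating before it couples. The fallback sets out from acid 5 and ester 1 and reverses the polarity to a classical acylation. Trifluoroacetic anhydride in toluene at 25 °C should turn 5 into 2,4-bis(benzyloxy)-5-chloro-3,6-dimethylbenzoic trifluoroacetic anhydride F1, an acylium-like donor that is not blocked by the ortho groups. F1 should acylate the free C4 hydroxyl of 1 (the C2 hydroxyl is chelated) to methyl 4-{[2,4-bis(benzyloxy)-5-chloro-3,6-dimethylbenzoyl]oxy}-2-hydroxy-3,6-dimethylbenzoate F2. BCl3 and pentamethylbenzene at −78 °C, as in step 10, then remove the two benzyl ethers, and the fallback rejoins the route at target 16.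

2. Step 8. The peracid may oxidise the benzyloxy-substituted arene, or the λ3-iodane may arylate a second molecule of 9 at C5 before trimethoxybenzene is present. The fallback sets out from iodide 9 and separates oxidation from arylation. NaBO3·4H2O in acetic acid at 45 °C should give methyl 2-(benzyloxy)-4-(diacetoxy-λ3-iodanyl)-3,6-dimethylbenzoate F3, which is isolated. F3 should condense with 10 in 2,2,2-trifluoroethanol at 25 °C, without added strong acid, to [3-(benzyloxy)-4-(methoxycarbonyl)-2,5-dimethylphenyl](2,4,6-trimethoxyphenyl)iodonium acetate F4. Anion exchange with TsOH·H2O in MeCN then brings the fallback back to the route at 12.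

3. Step 3. Thiolate attack at the benzylic carbons of the ethers may compete with demethylation of the ester, or the dealkylation may stop short. The fallback sets out from ester 4 and replaces dealkylation by a change of oxidation level. LiAlH4 in THF (0 → 25 °C) should reduce the ester to [2,4-bis(benzyloxy)-5-chloro-3,6-dimethylphenyl]methanol F5. Dess–Martin periodinane in CH2Cl2 should give 2,4-bis(benzyloxy)-5-chloro-3,6-dimethylbenzaldehyde F6. Pinnick oxidation (NaClO2, NaH2PO4, 2-methyl-2-butene, t-BuOH–H2O) should then return to the route at acid 5; ring A has no free position that hypochlorite could chlorinate.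

Further compounds
F1 | step 9 | 2,4-bis(benzyloxy)-5-chloro-3,6-dimethylbenzoic trifluoroacetic anhydride | O=C(OC(=O)C(F)(F)F)c1c(C)c(Cl)c(OCc2ccccc2)c(C)c1OCc1ccccc1
F2 | step 9 | methyl 4-{[2,4-bis(benzyloxy)-5-chloro-3,6-dimethylbenzoyl]oxy}-2-hydroxy-3,6-dimethylbenzoate | COC(=O)c1c(C)cc(OC(=O)c2c(C)c(Cl)c(OCc3ccccc3)c(C)c2OCc2ccccc2)c(C)c1O
F3 | step 8 | methyl 2-(benzyloxy)-4-(diacetoxy-λ3-iodanyl)-3,6-dimethylbenzoate | COC(=O)c1c(C)cc(I(OC(C)=O)OC(C)=O)c(C)c1OCc1ccccc1
F4 | step 8 | [3-(benzyloxy)-4-(methoxycarbonyl)-2,5-dimethylphenyl](2,4,6-trimethoxyphenyl)iodonium acetate | COC(=O)c1c(C)cc([I+]c2c(OC)cc(OC)cc2OC)c(C)c1OCc1ccccc1.CC(=O)[O-]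
F5 | step 3 | [2,4-bis(benzyloxy)-5-chloro-3,6-dimethylphenyl]methanol | OCc1c(C)c(Cl)c(OCc2ccccc2)c(C)c1OCc1ccccc1
F6 | step 3 | 2,4-bis(benzyloxy)-5-chloro-3,6-dimethylbenzaldehyde | O=Cc1c(C)c(Cl)c(OCc2ccccc2)c(C)c1OCc1ccccc1
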